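**Retrosynthetic overview**
1. Target ⇐ its 7,2'-bis-TBS ether ⇐ one-pot double sigmatropic rearrangement of a 5,4'-bis(O-prenyl)flavanone: 5-O-prenyl → 8-C-prenyl (Eu-catalysed Claisen–Cope) and 4'-O-prenyl → 5'-C-(1,1-dimethylallyl) (Claisen).
2. That bis-ether ⇐ (2S)-5,7,2'-trihydroxy-4'-prenyloxyflavanone by silylation of 7-OH/2'-OH and Mitsunobu etherification of the chelated 5-OH.
3. The flavanone ⇐ 4,5,7-trihydroxycoumarin + 2-hydroxy-4-prenyloxybenzaldehyde in one catalytic asymmetric cascade: Knoevenagel, translactonisation (new lactone ring), oxa-Michael (C ring, C2 set), then loss of the lactone carbonyl as CO2.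
4. Building blocks ⇐ phloroglucinol + malonic acid, and 2,4-dihydroxybenzaldehyde + prenyl bromide.
5. Ring order: A and B arenes are bought; sacrificial coumarin pyranone (step 1); B-ring lactone and chromanone C ring close together (step 3); the lactone ring is excised in the same pot.

Assumption: flavanone numbering (O1, C2, C4=O, B ring primed) is used for 11–17, and the single stereocentre of the target is C2 = S as read from the given SMILES.
Abbreviations: prenyl = 3-methylbut-2-en-1-yl; 1,1-dimethylallyl = 2-methylbut-3-en-2-yl; TBS = tert-butyldimethylsilyl.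

**Step 1**
Reactants: 1 phloroglucinol; 2 malonic acid
Product: 3 4,5,7-trihydroxy-2H-chromen-2-one (4,5,7-trihydroxycoumarin)
Conditions: ZnCl2, POCl3, 65 °C; then ice/H2O
Reagents that add atoms: none
Why: C-acylation of the symmetric, highly nucleophilic phloroglucinol by activated malonic acid, then lactonisation onto the neighbouring OH (Friedel–Crafts acylation/cyclodehydration, the classical 4-hydroxycoumarin synthesis); the symmetry of 1 allows only one product.

**Step 2**
Reactants: 4 2,4-dihydroxybenzaldehyde; 5 prenyl bromide (1-bromo-3-methylbut-2-ene)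
Product: 6 2-hydroxy-4-[(3-methylbut-2-en-1-yl)oxy]benzaldehyde
Conditions: KHCO3, MeCN, 60 °C
Reagents that add atoms: none
Why: Williamson etherification; the 2-OH is hydrogen-bonded to the formyl group, so the weak base deprotonates and alkylates only the more acidic 4-OH (SN2 on the primary allylic bromide).

**Step 3**
Reactants: 3 4,5,7-trihydroxycoumarin; 6 2-hydroxy-4-(prenyloxy)benzaldehyde
Product: 11 (2S)-5,7-dihydroxy-2-{2-hydroxy-4-[(3-methylbut-2-en-1-yl)oxy]phenyl}-2,3-dihydro-4H-chromen-4-one, via Knoevenagel ylidene-dione 7 (not isolated), via 3-aroylcoumarin 8 (not isolated), via tetracyclic enol lactone 9 (not isolated), via beta-keto acid 10 (not isolated)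
Conditions: 9-amino(9-deoxy)epi-quinidine 3,5-bis(CF3)phenyl thiourea (10 mol%), 4 Å MS, THF/PhMe 1:1, 25 °C, 3 added slowly to 6 (1.2 equiv); then AcOH/H2O, 55 °C
Reagents that add atoms: none
Why: Proposed new method: C3 of the 4-hydroxycoumarin condenses with the aldehyde (Knoevenagel) to ylidene-dione 7; its salicyl OH attacks the lactone carbonyl and expels the phloroglucinol oxygen (translactonisation, new pyranone ring, 8); the liberated A-ring phenoxide, ion-paired to the quinuclidinium while the thiourea binds the 1,3-dicarbonyl, adds 6-endo to C4 of the doubly activated coumarin (asymmetric oxa-Michael), closing the chromanone ring and setting C2 in 9 (the two ortho OH groups of the trihydroxybenzoyl unit are equivalent, so there is no regiochemical issue); aqueous AcOH then protonates the catalyst, hydrolyses the β-keto aryl lactone and the acid 10 loses CO2; the closest known reactions are the Knoevenagel/translactonisation of 4-hydroxycoumarins with salicylaldehydes to 3-(2-hydroxybenzoyl)coumarins and the bifunctional-thiourea-catalysed enantioselective oxa-Michael cyclisation/decarboxylation of 2'-hydroxy alkylidene β-keto esters to flavanones; the sense of induction on this new acceptor is not known in advance and is checked by CD on 11 (2S: negative Cotton effect near 290 nm), with the quinine-derived pseudoenantiomer giving the antipode.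

**Step 4**
Reactants: 11 (2S)-5,7,2'-trihydroxy-4'-(prenyloxy)flavanone
Product: 12 (2S)-7-[(tert-butyldimethylsilyl)oxy]-2-{2-[(tert-butyldimethylsilyl)oxy]-4-[(3-methylbut-2-en-1-yl)oxy]phenyl}-5-hydroxy-2,3-dihydro-4H-chromen-4-one
Conditions: TBSCl (2.2 equiv), imidazole, DMF, 0 °C → rt
Reagents that add atoms: tert-butyldimethylsilyl chloride, CC(C)(C)[Si](C)(C)Cl
Why: Chemoselective silylation of the two non-chelated phenols (7-OH, 2'-OH); the 5-OH is locked in a hydrogen bond to C4=O and stays free, and the mild conditions do not open the pyranone ring.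

**Step 5**
Reactants: 12 bis-TBS flavanone; 13 3-methylbut-2-en-1-ol (prenol)
Product: 14 (2S)-7-[(tert-butyldimethylsilyl)oxy]-2-{2-[(tert-butyldimethylsilyl)oxy]-4-[(3-methylbut-2-en-1-yl)oxy]phenyl}-5-[(3-methylbut-2-en-1-yl)oxy]-2,3-dihydro-4H-chromen-4-one
Conditions: PPh3, DIAD, THF, 0 °C → rt
Reagents that add atoms: none
Why: Mitsunobu etherification of the only remaining phenol with the primary allylic alcohol (SN2 at CH2), under neutral conditions that leave the aryl silyl ethers, the prenyl ether and C2 untouched.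

**Step 6**
Reactants: 14 5,4'-bis(O-prenyl) bis-TBS flavanone
Product: 16 (2S)-7-[(tert-butyldimethylsilyl)oxy]-2-{2-[(tert-butyldimethylsilyl)oxy]-4-hydroxy-5-(2-methylbut-3-en-2-yl)phenyl}-5-hydroxy-8-(3-methylbut-2-en-1-yl)-2,3-dihydro-4H-chromen-4-one, via C8-prenylated mono-rearranged ether 15 (not isolated)
Conditions: Eu(fod)3 (15 mol%), NaHCO3, PhCl, 85 °C, then 130 °C
Reagents that add atoms: none
Why: Two aromatic Claisen rearrangements in one pot: Eu(III) chelated between C4=O and O5 triggers ortho-Claisen to C6 and a Cope shift on to C8 (para-Claisen–Cope), returning a normal prenyl group at C8 and the free 5-OH (15); on further heating the 4'-O-prenyl ether undergoes a [3,3] shift to the unhindered C5' (C3' is flanked by OTBS, and a non-chelated meta oxygen directs para to itself), delivering the 1,1-dimethylallyl group by allyl inversion; no bond to C2 is involved and NaHCO3 suppresses acid-induced chroman formation.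

**Step 7**
Reactants: 16 doubly rearranged bis-TBS flavanone
Product: 17 (2S)-2-[2,4-dihydroxy-5-(2-methylbut-3-en-2-yl)phenyl]-5,7-dihydroxy-8-(3-methylbut-2-en-1-yl)-2,3-dihydro-4H-chromen-4-one (AChE-IN-17)
Conditions: KHF2, MeOH, rt
Reagents that add atoms: none
Why: Fluoride cleavage of the two aryl silyl ethers (Si–F bond formation) under near-neutral conditions, which avoids base-induced retro-oxa-Michael racemisation at C2 and acid-induced cyclisation of the prenyl groups onto neighbouring phenols.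

**Compound list**
1 | phloroglucinol (benzene-1,3,5-triol) | Oc1cc(O)cc(O)c1 | starting material
2 | malonic acid | OC(=O)CC(=O)O | starting material
3 | 4,5,7-trihydroxy-2H-chromen-2-one | O=c1cc(O)c2c(O)cc(O)cc2o1 | intermediate
4 | 2,4-dihydroxybenzaldehyde | O=Cc1ccc(O)cc1O | starting material
5 | prenyl bromide (1-bromo-3-methylbut-2-ene) | CC(C)=CCBr | starting material
6 | 2-hydroxy-4-[(3-methylbut-2-en-1-yl)oxy]benzaldehyde | CC(C)=CCOc1ccc(C=O)c(O)c1 | intermediate
7 | (3Z)-5,7-dihydroxy-3-({2-hydroxy-4-[(3-methylbut-2-en-1-yl)oxy]phenyl}methylidene)-2H-chromene-2,4(3H)-dione (aryl cis to the lactone carbonyl) | O=C1Oc2cc(O)cc(O)c2C(=O)/C1=C/c1ccc(OCC=C(C)C)cc1O | intermediate (not isolated)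
8 | 7-[(3-methylbut-2-en-1-yl)oxy]-3-(2,4,6-trihydroxybenzoyl)-2H-chromen-2-one | O=C(c1c(O)cc(O)cc1O)c1cc2ccc(OCC=C(C)C)cc2oc1=O | intermediate (not isolated)
9 | (12aR)-7,8,10-trihydroxy-3-[(3-methylbut-2-en-1-yl)oxy]-6H,12aH-chromeno[4,3-b]chromen-6-one (enol tautomer of the 6a,12a-dihydro-6,7-dione; C12a becomes flavanone C2) | CC(C)=CCOc1ccc2[C@H]3Oc4cc(O)cc(O)c4C(O)=C3C(=O)Oc2c1 | intermediate (not isolated)
10 | (2S)-5,7-dihydroxy-2-{2-hydroxy-4-[(3-methylbut-2-en-1-yl)oxy]phenyl}-4-oxochromane-3-carboxylic acid (C3 enolisable, not defined) | CC(C)=CCOc1ccc([C@H]2Oc3cc(O)cc(O)c3C(=O)C2C(=O)O)c(O)c1 | intermediate (not isolated)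
11 | (2S)-5,7-dihydroxy-2-{2-hydroxy-4-[(3-methylbut-2-en-1-yl)oxy]phenyl}-2,3-dihydro-4H-chromen-4-one | CC(C)=CCOc1ccc([C@@H]2CC(=O)c3c(O)cc(O)cc3O2)c(O)c1 | intermediate
12 | (2S)-7-(TBS-oxy)-2-{2-(TBS-oxy)-4-[(3-methylbut-2-en-1-yl)oxy]phenyl}-5-hydroxy-2,3-dihydro-4H-chromen-4-one | CC(C)=CCOc1ccc([C@@H]2CC(=O)c3c(O)cc(O[Si](C)(C)C(C)(C)C)cc3O2)c(O[Si](C)(C)C(C)(C)C)c1 | intermediate
13 | 3-methylbut-2-en-1-ol (prenol) | CC(C)=CCO | starting material
14 | (2S)-7-(TBS-oxy)-2-{2-(TBS-oxy)-4-[(3-methylbut-2-en-1-yl)oxy]phenyl}-5-[(3-methylbut-2-en-1-yl)oxy]-2,3-dihydro-4H-chromen-4-one | CC(C)=CCOc1ccc([C@@H]2CC(=O)c3c(OCC=C(C)C)cc(O[Si](C)(C)C(C)(C)C)cc3O2)c(O[Si](C)(C)C(C)(C)C)c1 | intermediate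
15 | (2S)-7-(TBS-oxy)-2-{2-(TBS-oxy)-4-[(3-methylbut-2-en-1-yl)oxy]phenyl}-5-hydroxy-8-(3-methylbut-2-en-1-yl)-2,3-dihydro-4H-chromen-4-one | CC(C)=CCOc1ccc([C@@H]2CC(=O)c3c(O)cc(O[Si](C)(C)C(C)(C)C)c(CC=C(C)C)c3O2)c(O[Si](C)(C)C(C)(C)C)c1 | intermediate (not isolated)
16 | (2S)-7-(TBS-oxy)-2-{2-(TBS-oxy)-4-hydroxy-5-(2-methylbut-3-en-2-yl)phenyl}-5-hydroxy-8-(3-methylbut-2-en-1-yl)-2,3-dihydro-4H-chromen-4-one | C=CC(C)(C)c1cc([C@@H]2CC(=O)c3c(O)cc(O[Si](C)(C)C(C)(C)C)c(CC=C(C)C)c3O2)c(O[Si](C)(C)C(C)(C)C)cc1O | intermediate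
17 | (2S)-2-[2,4-dihydroxy-5-(2-methylbut-3-en-2-yl)phenyl]-5,7-dihydroxy-8-(3-methylbut-2-en-1-yl)-2,3-dihydro-4H-chromen-4-one | C=CC(C)(C)c1cc([C@@H]2CC(=O)c3c(O)cc(O)c(CC=C(C)C)c3O2)c(O)cc1O | target

**Totals**
Total step count: 7.
Longest linear sequence: 6 steps (steps 2–7 from 4; equally steps 1 and 3–7 from 1).

**Three steps most likely to fail**

Step 3 (asymmetric triple cascade). The risks are dicoumarol-type bis-adducts, a sluggish Knoevenagel under a tertiary amine only, and above all incomplete enantiocontrol on a polyphenolic substrate. The fallback keeps the cascade as the ring-forming event but secures C2 by kinetic resolution instead. It sets out from 14 of insufficient ee and comes back at 14. Noyori-type asymmetric transfer hydrogenation (RuCl(p-cymene)[TsDPEN], the enantiomer matched to the 2R ketone, HCO2H/Et3N, EtOAc, rt) reduces only the unwanted (2R)-antipode to (2R,4R)-cis-7-(TBS-oxy)-2-{2-(TBS-oxy)-4-(prenyloxy)phenyl}-5-(prenyloxy)chroman-4-ol F1. This alcohol is removed by chromatography, leaving enantiopure 14.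

Step 5 (Mitsunobu at the chelated 5-OH). The 5-OH is hydrogen-bonded and flanked by the carbonyl, so the bulky prenyl transfer may stall or give SN2′ ether. The fallback sets out from 12 and comes back at 14. Pd(0)-catalysed Tsuji–Trost O-allylation (allyl tert-butyl carbonate, Pd(PPh3)4, THF, 50 °C) gives (2S)-5-(allyloxy)-7-(TBS-oxy)-2-{2-(TBS-oxy)-4-(prenyloxy)phenyl}chroman-4-one F2. Olefin cross-metathesis with 2-methyl-2-butene (Grubbs II, CH2Cl2, 40 °C) then converts the allyl ether into the prenyl ether 14; the trisubstituted B-ring prenyl ether is inert or degenerate under these conditions.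

Step 6 (double rearrangement). The non-chelated B-ring ether rearranges more slowly than the Eu-chelated A-ring ether, and forcing it may give C3' or abnormal Claisen products or erode ee. The fallback runs the two rearrangements on separate substrates; it sets out from 12 and comes back at the target 17.
- Thermal Claisen of 12 alone (o-dichlorobenzene, 165 °C, microwave; no A-ring allyl ether is present yet) gives (2S)-7-(TBS-oxy)-2-{2-(TBS-oxy)-4-hydroxy-5-(1,1-dimethylallyl)phenyl}-5-hydroxychroman-4-one F3.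
- TBSCl/imidazole silylates its 4'-OH to (2S)-7-(TBS-oxy)-2-{2,4-bis(TBS-oxy)-5-(1,1-dimethylallyl)phenyl}-5-hydroxychroman-4-one F4.
- Mitsunobu reaction with 13 gives (2S)-7-(TBS-oxy)-2-{2,4-bis(TBS-oxy)-5-(1,1-dimethylallyl)phenyl}-5-(prenyloxy)chroman-4-one F5.
- Eu(fod)3/NaHCO3 in PhCl at 85 °C gives (2S)-7-(TBS-oxy)-2-{2,4-bis(TBS-oxy)-5-(1,1-dimethylallyl)phenyl}-5-hydroxy-8-prenylchroman-4-one F6.
- KHF2/MeOH then gives 17.

**Further compounds**
F1 | step 3 | (2R,4R)-cis-7-(TBS-oxy)-2-{2-(TBS-oxy)-4-[(3-methylbut-2-en-1-yl)oxy]phenyl}-5-[(3-methylbut-2-en-1-yl)oxy]chroman-4-ol | CC(C)=CCOc1ccc([C@H]2C[C@@H](O)c3c(OCC=C(C)C)cc(O[Si](C)(C)C(C)(C)C)cc3O2)c(O[Si](C)(C)C(C)(C)C)c1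
F2 | step 5 | (2S)-5-(allyloxy)-7-(TBS-oxy)-2-{2-(TBS-oxy)-4-[(3-methylbut-2-en-1-yl)oxy]phenyl}chroman-4-one | CC(C)=CCOc1ccc([C@@H]2CC(=O)c3c(OCC=C)cc(O[Si](C)(C)C(C)(C)C)cc3O2)c(O[Si](C)(C)C(C)(C)C)c1
F3 | step 6 | (2S)-7-(TBS-oxy)-2-{2-(TBS-oxy)-4-hydroxy-5-(2-methylbut-3-en-2-yl)phenyl}-5-hydroxychroman-4-one | C=CC(C)(C)c1cc([C@@H]2CC(=O)c3c(O)cc(O[Si](C)(C)C(C)(C)C)cc3O2)c(O[Si](C)(C)C(C)(C)C)cc1O
F4 | step 6 | (2S)-7-(TBS-oxy)-2-{2,4-bis(TBS-oxy)-5-(2-methylbut-3-en-2-yl)phenyl}-5-hydroxychroman-4-one | C=CC(C)(C)c1cc([C@@H]2CC(=O)c3c(O)cc(O[Si](C)(C)C(C)(C)C)cc3O2)c(O[Si](C)(C)C(C)(C)C)cc1O[Si](C)(C)C(C)(C)C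
F5 | step 6 | (2S)-7-(TBS-oxy)-2-{2,4-bis(TBS-oxy)-5-(2-methylbut-3-en-2-yl)phenyl}-5-[(3-methylbut-2-en-1-yl)oxy]chroman-4-one | C=CC(C)(C)c1cc([C@@H]2CC(=O)c3c(OCC=C(C)C)cc(O[Si](C)(C)C(C)(C)C)cc3O2)c(O[Si](C)(C)C(C)(C)C)cc1O[Si](C)(C)C(C)(C)C
F6 | step 6 | (2S)-7-(TBS-oxy)-2-{2,4-bis(TBS-oxy)-5-(2-methylbut-3-en-2-yl)phenyl}-5-hydroxy-8-(3-methylbut-2-en-1-yl)chroman-4-one | C=CC(C)(C)c1cc([C@@H]2CC(=O)c3c(O)cc(O[Si](C)(C)C(C)(C)C)c(CC=C(C)C)c3O2)c(O[Si](C)(C)C(C)(C)C)cc1O[Si](C)(C)C(C)(C)C
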